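A direct plan would benzylate a hydroxydimethoxybenzaldehyde to A1, condense it (Perkin) with (3-methoxyphenyl)acetic acid A2 to the stilbene acid A3, decarboxylate and hydrogenate to the phenolic bibenzyl A4, arylate this by SNAr to the aldehyde A5, repeat the three bridge-building steps to the tetramethyl ether A6, and demethylate.
Its weakest steps would be:
- the two copper/quinoline protodecarboxylations near 210 °C, which would excise a carbon added one step earlier and would tend to char electron-rich stilbene acids;
- the benzyl protection and its hydrogenolytic removal, which would add operations but no skeleton;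
- the separate condensation, decarboxylation and hydrogenation for each bridge in turn, which would make the route long and strictly linear.

The route rests on the observation that each terminal unit of the target, a phenol ring (A or D) with its hydroxyl at C1 and the saturated bridge at C3, is a constitutional isomer of a 3-(2-arylethenyl)cyclohex-2-enone. Rings A and D are therefore not bought as arenes. Both arms are attached as 3-methylcyclohex-2-enone by a twofold vinylogous aldol condensation onto a diaryl ether dialdehyde, and one palladium-mediated isoaromatisation then creates both phenol rings and both CH2CH2 bridges at once. Hydrogen only changes place, so no carboxyl group is added and excised, no phenol needs a benzyl mask, and the two bridges arise together rather than one after the other.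

Key step: step 3

Remark: rings A and D are the terminal 3-hydroxyphenyl rings, ring B is the 1,4-phenylene ring and ring C is the catechol ring. The target has no stereocentre. Compounds 1, 2 and 4 are assumed to be purchased.

Step 1
Reactants: 1 3-hydroxy-4,5-dimethoxybenzaldehyde; 2 4-fluorobenzaldehyde
Product: 3 3-(4-formylphenoxy)-4,5-dimethoxybenzaldehyde
Conditions: K2CO3 (1.5 equiv), DMF, 120 °C, argon
Reagents that add atoms: none
Why: Nucleophilic aromatic substitution (SNAr), in which the para-formyl group activates the C–F bond of 2 towards the phenoxide of 1 and both non-enolisable aldehydes survive carbonate, so that the diaryl ether is made at the outset from two simple arenes with both bridge anchors in place.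

Step 2
Reactants: 3 3-(4-formylphenoxy)-4,5-dimethoxybenzaldehyde; 4 3-methylcyclohex-2-en-1-one
Product: 5 3-[(E)-2-(4-{2,3-dimethoxy-5-[(E)-2-(3-oxocyclohex-1-en-1-yl)ethenyl]phenoxy}phenyl)ethenyl]cyclohex-2-en-1-one
Conditions: 4 (3 equiv), NaOMe (0.5 equiv), MeOH/THF, rt to 50 °C
Reagents that add atoms: none
Why: Twofold vinylogous aldol (Claisen–Schmidt) condensation, in which under reversible alkoxide conditions the extended dienolate of 4 should attack the non-enolisable aldehydes through its exocyclic methyl carbon, as is known for isophorone and piperitone, and E1cB loss of water should give the linearly conjugated (E,E)-bis-dienone as the thermodynamic sink, with no stereocentre formed and an alkene geometry that is erased in step 3.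

Step 3
Reactants: 5 3-[(E)-2-(4-{2,3-dimethoxy-5-[(E)-2-(3-oxocyclohex-1-en-1-yl)ethenyl]phenoxy}phenyl)ethenyl]cyclohex-2-en-1-one
Product: 6 3-[2-(4-{5-[2-(3-hydroxyphenyl)ethyl]-2,3-dimethoxyphenoxy}phenyl)ethyl]phenol
Conditions: 10% Pd/C (0.2 equiv Pd), K2CO3 (0.2 equiv), degassed DMA, 150 °C, sealed tube, argon; then dilute HCl
Reagents that add atoms: none
Why: Proposed new method: each 3-(2-arylethenyl)cyclohex-2-enone arm of 5 is a constitutional isomer of a 3-(2-arylethyl)phenol, and zerovalent palladium on carbon should interconvert them by hydrogen transfer: it takes two hydrogens from the ring (C5 and C6, through a surface enolate and beta-hydride elimination), the resulting cyclohexa-2,5-dienone tautomerises to the phenol, and the hydride is passed to the conjugated exocyclic C=C of the same or another arm. The closest known reaction types are the palladium-on-carbon isoaromatisation of alkenyl- and alkylidene-cyclohexenones to alkylphenols (carvone to carvacrol, 2-benzylidenecyclohexanones to 2-benzylphenols) and the palladium-catalysed dehydrogenation of 3-substituted cyclohexenones to meta-substituted phenols. No ring is closed, since the six-membered carbocycles of 4 are aromatised to rings A and D, and the hydroxyl group must end up meta to the bridge because C1 (carbonyl) and C3 of the enone keep their 1,3-relationship. No stereocentre is formed and the E geometry of both alkenes is erased. The step needs hydrogen to be handed to the bridges and not lost or spent on the ring, which the closed vessel and the thermodynamics should secure: an over-reduced ring is dehydrogenated again, a transient hydroxystilbene is reduced, and every species should converge on the aromatic isomer. Aryl ethers, methyl ethers and the new phenols are inert under these weakly basic conditions.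

Step 4
Reactants: 6 3-[2-(4-{5-[2-(3-hydroxyphenyl)ethyl]-2,3-dimethoxyphenoxy}phenyl)ethyl]phenol
Product: 7 perrottetin F
Conditions: BBr3 (6 equiv), CH2Cl2, −78 °C to rt; then ice-water, argon
Reagents that add atoms: none
Why: Lewis acid-mediated aryl methyl ether cleavage, in which BBr3 coordinates each methoxy oxygen and bromide removes the methyl group by SN2, the two free phenols only consume reagent as aryloxyboranes, and hydrolysis should release the catechol while the diaryl ether and the CH2CH2 bridges stay intact.

## Compound list

1 | 3-hydroxy-4,5-dimethoxybenzaldehyde | COc1cc(C=O)cc(O)c1OC | starting material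
2 | 4-fluorobenzaldehyde | O=Cc1ccc(F)cc1 | starting material
3 | 3-(4-formylphenoxy)-4,5-dimethoxybenzaldehyde | COc1cc(C=O)cc(Oc2ccc(C=O)cc2)c1OC | intermediate
4 | 3-methylcyclohex-2-en-1-one | CC1=CC(=O)CCC1 | starting material
5 | 3-[(E)-2-(4-{2,3-dimethoxy-5-[(E)-2-(3-oxocyclohex-1-en-1-yl)ethenyl]phenoxy}phenyl)ethenyl]cyclohex-2-en-1-one (E,E-bis-dienone) | O=C1C=C(/C=C/c2ccc(Oc3cc(/C=C/C4=CC(=O)CCC4)cc(OC)c3OC)cc2)CCC1 | intermediate
6 | 3-[2-(4-{5-[2-(3-hydroxyphenyl)ethyl]-2,3-dimethoxyphenoxy}phenyl)ethyl]phenol (perrottetin F with ring C as its dimethyl ether) | Oc1cccc(CCc2ccc(Oc3cc(CCc4cccc(O)c4)cc(OC)c3OC)cc2)c1 | intermediate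
7 | perrottetin F, 5-[2-(3-hydroxyphenyl)ethyl]-3-{4-[2-(3-hydroxyphenyl)ethyl]phenoxy}benzene-1,2-diol (achiral) | Oc1cccc(CCc2ccc(Oc3cc(CCc4cccc(O)c4)cc(O)c3O)cc2)c1 | target

Total step count: 4. Longest linear sequence: 4 steps (1 → 3 → 5 → 6 → 7).

Steps most likely to fail:

Step 3 (proposed new method). The hydrogen taken from the rings could leave the catalyst as gas instead of being transferred to the bridges, the reaction could stall at partly reduced rings, or the dienone could oligomerise under base at 150 °C. The fallback uses known chemistry, sets out from 5 and comes back at 6. Both arms of 5 would be fully hydrogenated (H2, 1 atm, 10% Pd/C, EtOAc, rt) to the bis-cyclohexanone 3-[2-(4-{2,3-dimethoxy-5-[2-(3-oxocyclohexyl)ethyl]phenoxy}phenyl)ethyl]cyclohexan-1-one F1, a stereoisomer mixture of no consequence. F1 would then be aromatised by twofold aerobic palladium-catalysed dehydrogenation of the 3-substituted cyclohexanones (Pd(OCOCF3)2, 2-(dimethylamino)pyridine, TsOH, O2 1 atm, DMSO, 80 °C) to give 6.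

Step 2. The dienolate could lose site selectivity and attack through ring carbon C6 or C2 instead of the exocyclic methyl group, the enone could self-condense, or the reaction could stall after one arm. The fallback gives up the built rings for purchased arenes, sets out from 3 and comes back at 6. Twofold Wittig methylenation of 3 (Ph3PCH3Br, KOtBu, THF, 0 °C) would give 5-ethenyl-3-(4-ethenylphenoxy)-1,2-dimethoxybenzene F2. Anti-Markovnikov hydroboration of both vinyl groups (9-BBN, THF, 0 °C to rt) would give the bis-borane 9-[2-(4-{5-[2-(9-borabicyclo[3.3.1]nonan-9-yl)ethyl]-2,3-dimethoxyphenoxy}phenyl)ethyl]-9-borabicyclo[3.3.1]nonane F3, which would not be isolated. A twofold B-alkyl Suzuki–Miyaura coupling with 3-bromophenol (PdCl2(dppf), dppf = 1,1'-bis(diphenylphosphino)ferrocene, aqueous K3PO4, THF/DMF, 65 °C) would then give 6.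

Step 1. Substitution by a phenoxide flanked by a methoxy group could be sluggish, and the aldehydes could degrade in hot basic DMF. The fallback replaces SNAr by an oxidative copper coupling, sets out from 1 and comes back at 3. A Chan–Lam coupling of 1 with (4-formylphenyl)boronic acid (Cu(OAc)2, pyridine, 4 Å molecular sieves, CH2Cl2, air, rt) would give 3 directly, and no new compound would be made (F0).

Further compounds

F1 | step 3 | 3-[2-(4-{2,3-dimethoxy-5-[2-(3-oxocyclohexyl)ethyl]phenoxy}phenyl)ethyl]cyclohexan-1-one (mixture of stereoisomers at the two ring CH carbons) | O=C1CCCC(CCc2ccc(Oc3cc(CCC4CCCC(=O)C4)cc(OC)c3OC)cc2)C1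
F2 | step 2 | 5-ethenyl-3-(4-ethenylphenoxy)-1,2-dimethoxybenzene | C=Cc1ccc(Oc2cc(C=C)cc(OC)c2OC)cc1
F3 | step 2 | 9-[2-(4-{5-[2-(9-borabicyclo[3.3.1]nonan-9-yl)ethyl]-2,3-dimethoxyphenoxy}phenyl)ethyl]-9-borabicyclo[3.3.1]nonane | COc1cc(CCB2C3CCCC2CCC3)cc(Oc2ccc(CCB3C4CCCC3CCC4)cc2)c1OC
F0 | step 1 | none | none
A1 | direct plan | 3-(benzyloxy)-4,5-dimethoxybenzaldehyde | O=Cc1cc(OCc2ccccc2)c(OC)c(OC)c1
A2 | direct plan | (3-methoxyphenyl)acetic acid | COc1cccc(CC(=O)O)c1
A3 | direct plan | (2E)-3-[3-(benzyloxy)-4,5-dimethoxyphenyl]-2-(3-methoxyphenyl)prop-2-enoic acid | OC(=O)/C(c1cccc(OC)c1)=C/c1cc(OCc2ccccc2)c(OC)c(OC)c1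
A4 | direct plan | 2,3-dimethoxy-5-[2-(3-methoxyphenyl)ethyl]phenol | COc1cccc(CCc2cc(O)c(OC)c(OC)c2)c1
A5 | direct plan | 4-{2,3-dimethoxy-5-[2-(3-methoxyphenyl)ethyl]phenoxy}benzaldehyde | COc1cccc(CCc2cc(Oc3ccc(C=O)cc3)c(OC)c(OC)c2)c1
A6 | direct plan | 1,2-dimethoxy-5-[2-(3-methoxyphenyl)ethyl]-3-{4-[2-(3-methoxyphenyl)ethyl]phenoxy}benzene | COc1cccc(CCc2ccc(Oc3cc(CCc4cccc(OC)c4)cc(OC)c3OC)cc2)c1
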